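**Retrosynthetic overview**
- The target, a (5R)-β-hydroxy ketone, is taken back to a tris-O-benzyl δ-hydroxy-β-keto ester; one hydrogenolysis removes all three benzyl groups and the extra carboxyl carbon is lost as CO2.
- Key disconnection C2–C3: Claisen-type ring opening of an (R)-4-(2-arylethyl)oxetan-2-one (acyl half) by the lithium enolate of benzyl 3-(4-benzyloxy-3,5-dimethoxyphenyl)propanoate (alkyl half).
- Enabling feature: the C3 carbonyl carbon and the C5 carbinol oxygen are 1,3-related (O5–C5–C4–C3), so the acyl half is a ring-opened oxetan-2-one. Tying O5 to C3 makes C3 a strained acyl donor that carries its own hydroxyl protection; C2 is α to C3 and can be carried as an ester α-carbon.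
- The β-lactone comes from 3-(4-benzyloxy-3-methoxyphenyl)propanal by a catalytic asymmetric ketene–aldehyde [2+2], which sets C5; the aldehyde comes from dihydroconiferyl alcohol and the ester from sinapic acid.
- Rings: both arenes are bought; the only ring formed is the temporary oxetan-2-one (step 3), opened again in step 6.

Key step: step 6

Remark: in step 3 O-trimethylsilylquinidine is assumed to give the (4R)-lactone from ketene and an unbranched aldehyde; if the sense of induction is the reverse, the pseudoenantiomeric O-trimethylsilylquinine is used with no other change.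

Step 1
Reactants: 1 4-(3-hydroxypropyl)-2-methoxyphenol (dihydroconiferyl alcohol)
Product: 2 3-[4-(benzyloxy)-3-methoxyphenyl]propan-1-ol
Conditions: BnBr (1.1 equiv), K2CO3, acetone, reflux
Reagents that add atoms: benzyl bromide, BrCc1ccccc1
Why: Williamson ether synthesis, in which carbonate deprotonates only the phenol and not the primary alcohol, so benzylation should be selective for the phenolic oxygen.

Step 2
Reactants: 2 3-[4-(benzyloxy)-3-methoxyphenyl]propan-1-ol
Product: 3 3-[4-(benzyloxy)-3-methoxyphenyl]propanal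
Conditions: TEMPO (10 mol%), PhI(OAc)2 (1.1 equiv), CH2Cl2, rt
Reagents that add atoms: none
Why: TEMPO/oxoammonium-catalysed alcohol oxidation with PhI(OAc)2 as terminal oxidant should stop at the aldehyde and leave the benzyl ether and the electron-rich ring alone.

Step 3
Reactants: 3 3-[4-(benzyloxy)-3-methoxyphenyl]propanal
Product: 4 (4R)-4-{2-[4-(benzyloxy)-3-methoxyphenyl]ethyl}oxetan-2-one
Conditions: AcCl (slow addition), iPr2NEt, O-trimethylsilylquinidine (10 mol%), LiClO4, CH2Cl2/Et2O, −78 °C
Reagents that add atoms: acetyl chloride, CC(=O)Cl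
Why: Catalytic asymmetric acyl halide–aldehyde cyclocondensation (Wynberg-type ketene–aldehyde [2+2] in its alkaloid/LiClO4 form), in which ketene formed in situ is bound by the alkaloid as a chiral ammonium enolate that adds to one face of the lithium-activated aldehyde before the four-membered ring closes, so the catalyst sets the R centre that becomes C5 of the target.

Step 4
Reactants: 5 (E)-3-(4-hydroxy-3,5-dimethoxyphenyl)prop-2-enoic acid (sinapic acid)
Product: 6 3-(4-hydroxy-3,5-dimethoxyphenyl)propanoic acid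
Conditions: H2 (1 atm), 10% Pd/C, MeOH, rt
Reagents that add atoms: none
Why: Heterogeneous catalytic hydrogenation should saturate the cinnamic C=C bond and touch neither the arene nor the acid.

Step 5
Reactants: 6 3-(4-hydroxy-3,5-dimethoxyphenyl)propanoic acid
Product: 7 benzyl 3-[4-(benzyloxy)-3,5-dimethoxyphenyl]propanoate
Conditions: BnBr (2.3 equiv), K2CO3, DMF, 60 °C
Reagents that add atoms: benzyl bromide, BrCc1ccccc1
Why: Double O-alkylation (carboxylate esterification and Williamson etherification) should install in one operation the phenol protection and the benzyl ester that serves as the removable activating group at C2.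

Step 6
Reactants: 7 benzyl 3-[4-(benzyloxy)-3,5-dimethoxyphenyl]propanoate (2.4 equiv); 4 (4R)-4-{2-[4-(benzyloxy)-3-methoxyphenyl]ethyl}oxetan-2-one
Product: 9 benzyl (5R)-2-{[4-(benzyloxy)-3,5-dimethoxyphenyl]methyl}-7-[4-(benzyloxy)-3-methoxyphenyl]-5-hydroxy-3-oxoheptanoate (both C2 epimers), via lithium ester enolate 8 (not isolated)
Conditions: LDA (2.3 equiv), THF, −78 °C; then 4 in THF added slowly, −78 °C; AcOH/THF quench at −78 °C
Reagents that add atoms: none
Why: The lithium enolate 8 should add through carbon to the carbonyl carbon of the strained oxetan-2-one 4, and collapse of the tetrahedral intermediate with acyl C–O cleavage forms the C2–C3 bond, makes C3 the ketone and releases O5 as its lithium alkoxide in the same event. The closest known reaction type is the Claisen-type ring opening of enantioenriched 4-alkyloxetan-2-ones by lithium ester enolates to δ-hydroxy-β-keto esters. No ring is closed (the four-membered ring is opened), and the only new stereocentre, C2, is formed without control and is of no consequence because it is erased in step 7. C5 keeps its R configuration because its C–O bond is never broken. The step needs acyl–oxygen over alkyl–oxygen cleavage and a single addition: the hard lithium enolate at −78 °C and the ring strain favour carbonyl attack, and the adduct is at once deprotonated by the second equivalent of 8 to its unreactive β-keto ester enolate, which makes the opening irreversible and blocks a second addition.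

Step 7
Reactants: 9 benzyl (5R)-2-{[4-(benzyloxy)-3,5-dimethoxyphenyl]methyl}-7-[4-(benzyloxy)-3-methoxyphenyl]-5-hydroxy-3-oxoheptanoate
Product: 11 (5R)-5-hydroxy-7-(4-hydroxy-3-methoxyphenyl)-1-(4-hydroxy-3,5-dimethoxyphenyl)heptan-3-one (the target), via free beta-keto acid 10 (not isolated)
Conditions: H2 (1 atm), 10% Pd/C, EtOAc–EtOH, rt; filter; 40 °C
Reagents that add atoms: none
Why: Pd-catalysed hydrogenolysis should remove all three O-benzyl groups under neutral conditions, and the resulting 2-substituted 3-oxo acid should lose CO2 through the usual six-membered cyclic transition state on gentle warming, which leaves the aldol unit and the C5 centre untouched.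

**Compound list**
1 | 4-(3-hydroxypropyl)-2-methoxyphenol (dihydroconiferyl alcohol) | COc1cc(CCCO)ccc1O | starting material
2 | 3-[4-(benzyloxy)-3-methoxyphenyl]propan-1-ol | COc1cc(CCCO)ccc1OCc1ccccc1 | intermediate
3 | 3-[4-(benzyloxy)-3-methoxyphenyl]propanal | COc1cc(CCC=O)ccc1OCc1ccccc1 | intermediate
4 | (4R)-4-{2-[4-(benzyloxy)-3-methoxyphenyl]ethyl}oxetan-2-one | COc1cc(CC[C@@H]2CC(=O)O2)ccc1OCc1ccccc1 | intermediate
5 | (E)-3-(4-hydroxy-3,5-dimethoxyphenyl)prop-2-enoic acid (sinapic acid) | COc1cc(/C=C/C(=O)O)cc(OC)c1O | starting material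
6 | 3-(4-hydroxy-3,5-dimethoxyphenyl)propanoic acid | COc1cc(CCC(=O)O)cc(OC)c1O | intermediate
7 | benzyl 3-[4-(benzyloxy)-3,5-dimethoxyphenyl]propanoate | COc1cc(CCC(=O)OCc2ccccc2)cc(OC)c1OCc1ccccc1 | intermediate
8 | lithium enolate of 7 (enolate geometry not specified, of no consequence; not isolated) | COc1cc(CC=C(O[Li])OCc2ccccc2)cc(OC)c1OCc1ccccc1 | intermediate
9 | benzyl (5R)-2-{[4-(benzyloxy)-3,5-dimethoxyphenyl]methyl}-7-[4-(benzyloxy)-3-methoxyphenyl]-5-hydroxy-3-oxoheptanoate (both C2 epimers) | COc1cc(CC[C@@H](O)CC(=O)C(Cc2cc(OC)c(OCc3ccccc3)c(OC)c2)C(=O)OCc2ccccc2)ccc1OCc1ccccc1 | intermediate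
10 | (5R)-5-hydroxy-2-[(4-hydroxy-3,5-dimethoxyphenyl)methyl]-7-(4-hydroxy-3-methoxyphenyl)-3-oxoheptanoic acid (both C2 epimers; not isolated) | COc1cc(CC[C@@H](O)CC(=O)C(Cc2cc(OC)c(O)c(OC)c2)C(=O)O)ccc1O | intermediate
11 | (5R)-5-hydroxy-7-(4-hydroxy-3-methoxyphenyl)-1-(4-hydroxy-3,5-dimethoxyphenyl)heptan-3-one | COc1cc(CC[C@@H](O)CC(=O)CCc2cc(OC)c(O)c(OC)c2)ccc1O | target

**Step count**
Total steps: 7. Longest linear sequence: 5 (steps 1, 2, 3, 6, 7).

**Steps most likely to fail**

Step 6. The enolate may act as a base towards the lactone α-CH2 or attack the alkyl C–O carbon, and the liberated alkoxide may cyclise onto the benzyl ester, so the C-acylation could be eroded. Fallback, setting out from 4 and returning at 11: the lactone is opened with MeNH(OMe)·HCl/Me2AlCl in CH2Cl2 to the Weinreb amide (3R)-5-[4-(benzyloxy)-3-methoxyphenyl]-3-hydroxy-N-methoxy-N-methylpentanamide F1. Separately, purchased 4-(benzyloxy)-3,5-dimethoxybenzaldehyde F2 is homologated with the Ohira–Bestmann reagent (K2CO3, MeOH) to 2-(benzyloxy)-5-ethynyl-1,3-dimethoxybenzene F3. Deprotonation of F3 with n-BuLi gives its lithium acetylide F4, of which three equivalents are added to F1 in THF at −78 to 0 °C to form the same C2–C3 bond at the alkyne oxidation level in (5R)-1-[4-(benzyloxy)-3,5-dimethoxyphenyl]-7-[4-(benzyloxy)-3-methoxyphenyl]-5-hydroxyhept-1-yn-3-one F5. Hydrogenation of F5 (H2, Pd/C, EtOAc) should saturate the triple bond and cleave both benzyl ethers to give 11.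

Step 3. Ketene dimerisation may outrun the cycloaddition, or facial discrimination may be insufficient with this aldehyde. Fallback, setting out from 3 and returning at 4: Roskamp homologation of 3 (ethyl diazoacetate, SnCl2 cat., CH2Cl2) gives ethyl 5-[4-(benzyloxy)-3-methoxyphenyl]-3-oxopentanoate F6. Noyori hydrogenation with a Ru(II)–(R)-BINAP catalyst (H2, EtOH) should give ethyl (3R)-5-[4-(benzyloxy)-3-methoxyphenyl]-3-hydroxypentanoate F7, with the benzyl ether untouched. Saponification (LiOH, THF/H2O) gives (3R)-5-[4-(benzyloxy)-3-methoxyphenyl]-3-hydroxypentanoic acid F8. Carboxyl-activating lactonisation (PhSO2Cl, pyridine, 0 °C), which proceeds with retention at the carbinol carbon, closes F8 to 4.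

Step 7. Lactonisation of the free hydroxy keto acid onto the C5 hydroxyl (dihydropyranone formation) may compete with decarboxylation, or the aldol may dehydrate on warming. Fallback, setting out from 9 and returning at 11: the C5 hydroxyl is silylated (TBSCl, imidazole, DMF) to benzyl (5R)-2-{[4-(benzyloxy)-3,5-dimethoxyphenyl]methyl}-7-[4-(benzyloxy)-3-methoxyphenyl]-5-[(tert-butyldimethylsilyl)oxy]-3-oxoheptanoate F9. Hydrogenolysis (H2, Pd/C, EtOAc) gives the silyloxy keto acid (5R)-5-[(tert-butyldimethylsilyl)oxy]-2-[(4-hydroxy-3,5-dimethoxyphenyl)methyl]-7-(4-hydroxy-3-methoxyphenyl)-3-oxoheptanoic acid F10, which cannot lactonise and should decarboxylate in the flask to (5R)-5-[(tert-butyldimethylsilyl)oxy]-7-(4-hydroxy-3-methoxyphenyl)-1-(4-hydroxy-3,5-dimethoxyphenyl)heptan-3-one F11. Desilylation of F11 with HF·pyridine in THF gives 11.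

**Further compounds**
F1 | step 6 | (3R)-5-[4-(benzyloxy)-3-methoxyphenyl]-3-hydroxy-N-methoxy-N-methylpentanamide | COc1cc(CC[C@@H](O)CC(=O)N(C)OC)ccc1OCc1ccccc1
F2 | step 6 | 4-(benzyloxy)-3,5-dimethoxybenzaldehyde (bought, not made) | COc1cc(C=O)cc(OC)c1OCc1ccccc1
F3 | step 6 | 2-(benzyloxy)-5-ethynyl-1,3-dimethoxybenzene | COc1cc(C#C)cc(OC)c1OCc1ccccc1
F4 | step 6 | lithium acetylide of F3 (not isolated) | COc1cc(C#C[Li])cc(OC)c1OCc1ccccc1
F5 | step 6 | (5R)-1-[4-(benzyloxy)-3,5-dimethoxyphenyl]-7-[4-(benzyloxy)-3-methoxyphenyl]-5-hydroxyhept-1-yn-3-one | COc1cc(CC[C@@H](O)CC(=O)C#Cc2cc(OC)c(OCc3ccccc3)c(OC)c2)ccc1OCc1ccccc1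
F6 | step 3 | ethyl 5-[4-(benzyloxy)-3-methoxyphenyl]-3-oxopentanoate | COc1cc(CCC(=O)CC(=O)OCC)ccc1OCc1ccccc1
F7 | step 3 | ethyl (3R)-5-[4-(benzyloxy)-3-methoxyphenyl]-3-hydroxypentanoate | COc1cc(CC[C@@H](O)CC(=O)OCC)ccc1OCc1ccccc1
F8 | step 3 | (3R)-5-[4-(benzyloxy)-3-methoxyphenyl]-3-hydroxypentanoic acid | COc1cc(CC[C@@H](O)CC(=O)O)ccc1OCc1ccccc1
F9 | step 7 | benzyl (5R)-2-{[4-(benzyloxy)-3,5-dimethoxyphenyl]methyl}-7-[4-(benzyloxy)-3-methoxyphenyl]-5-[(tert-butyldimethylsilyl)oxy]-3-oxoheptanoate (both C2 epimers) | COc1cc(CC[C@@H](O[Si](C)(C)C(C)(C)C)CC(=O)C(Cc2cc(OC)c(OCc3ccccc3)c(OC)c2)C(=O)OCc2ccccc2)ccc1OCc1ccccc1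
F10 | step 7 | (5R)-5-[(tert-butyldimethylsilyl)oxy]-2-[(4-hydroxy-3,5-dimethoxyphenyl)methyl]-7-(4-hydroxy-3-methoxyphenyl)-3-oxoheptanoic acid (not isolated) | COc1cc(CC[C@@H](O[Si](C)(C)C(C)(C)C)CC(=O)C(Cc2cc(OC)c(O)c(OC)c2)C(=O)O)ccc1O
F11 | step 7 | (5R)-5-[(tert-butyldimethylsilyl)oxy]-7-(4-hydroxy-3-methoxyphenyl)-1-(4-hydroxy-3,5-dimethoxyphenyl)heptan-3-one | COc1cc(CC[C@@H](O[Si](C)(C)C(C)(C)C)CC(=O)CCc2cc(OC)c(O)c(OC)c2)ccc1O
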